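The readings were generated by integration for an exercise; scatter was added.

I cannot read the effect of the precatalyst charge off these runs: both stand at 16 mM.

| flask | starting material | second substrate | precatalyst | remark |
|---|---|---|---|---|
| south-east | 0.40 M | 0.40 M | 16 mM | run made earlier |
| east | 1.6 M | 0.40 M | 16 mM | run made earlier |
| flask | 0.80 M | 0.400 M | 16 mM |  |

| run | time / min | target / % | starting material / % |
|---|---|---|---|
| south-east | 6.00 | 0.6 | 99.7 |
| south-east | 12.0 | 0.1 | 99.7 |
| south-east | 15.0 | 1.3 | 98.4 |
| south-east | 25.0 | 1.9 | 97.1 |
| south-east | 30.0 | 3.6 | 95.7 |
| south-east | 40.0 | 6.1 | 93.5 |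
| east | 6.00 | 0.3 | 99.9 |
| east | 12.0 | 1.7 | 99.8 |
| east | 15.0 | 0.6 | 100.2 |
| east | 25.0 | 1.4 | 97.2 |
| east | 30.0 | 1.9 | 98.1 |
| east | 40.0 | 2.8 | 96.2 |

(standard deviation of a reading: 0.5 percentage points)

- no earlier run changes the charge of precatalyst; that part of a forecast is a guess

- factor on the rate of making target when 20% of the starting material are converted if precatalyst is charged twice over
- factor on the rate when 20% of the starting material are converted if precatalyst is charged at 150 mM instead

1. The bench rule I start from: the rate follows the catalyst charged. So I reckon a factor of 2 for the doubled charge and 9.38 for 150 mM.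

2. That rule needs catalyst that reaches the look unworn, so I count the turnovers asked (the turnover number at the look), meaning the target wanted at the look per catalyst charged. In this flask, 20% of 0.80 M against 16 mM asks 10.0 turnovers. At 150 mM it asks 1.07.

3. Here is the border. The last east reading, after 40.0 min, stands at 2.80 turnovers, so this flask asks more than the readings reach.

4. I commit to the rule's numbers, marked as lying past that border. The forecast says 1.5 and 3.4, and the first is lower than mine. Of its factors it says: “These catalyst factors are a guess, since no run varied the charge.”

The simulation gives 2.55 and 8.92.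

    starting material + free catalyst ⇌ catalyst intermediate A (K = 3.30 M⁻¹, k = 0.0178 M⁻¹ s⁻¹)
    catalyst intermediate A → free catalyst + target (k = 0.00558 s⁻¹)
    second substrate + free catalyst ⇌ catalyst intermediate B (K = 4.70 M⁻¹, k = 0.0249 M⁻¹ s⁻¹)
    catalyst intermediate B → free catalyst + second product (k = 0.00363 s⁻¹)
    catalyst intermediate A → spent catalyst (k = 2.58 × 10⁻⁴ s⁻¹)
    precatalyst → free catalyst (k = 6.31 × 10⁻⁴ s⁻¹)

Target and spent catalyst both leave catalyst intermediate A, so each turnover sends 4.62% of the catalyst charged to spent catalyst. The 10.0 turnovers asked count all converted starting material as target, but some of it sits in catalyst intermediate A and spent catalyst. That leaves 9.37 turnovers made, which put 43.3% of the catalyst charged in spent catalyst by the look at 130 min. In the run without that step, the rate at the look is 1.78 times the actual one. With the charge doubled, the same look asks 5.00 turnovers, and the simulated factor there is 2.55, more than 2.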